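**Retrosynthetic overview**

1. The plan rests on ring A being a hydroquinone monomethyl ether: C1 carries the aryl ether oxygen, C4 (para) the OMe and C2 (ortho) the CH2 link to an imidazole. A carbene carbon, a CO ligand and the β-carbon of an alkenyl carbene lay down exactly this pattern in a chromium benzannulation.
2. Both imidazoles are cut last, each back to an arylacetaldehyde carbon (imidazole C2), glyoxal (C4–C5) and two NH3; the bis-aldehyde goes back to a bis(2-hydroxyethyl) diaryl ether.
3. The C1–O aryl ether bond is cut to ring A phenol 12 and ring B iodide 15 (Ullmann coupling); ring B is bought as 3-iodophenylacetic acid.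
4. Ring A phenol is cut across C4–C5, C6–C1 and C1–C2 to the alkenyl(methoxy)carbene complex 8, one CO and Me3SiC≡CH 9, used as an acetylene surrogate whose silicon is removed afterwards; 8 comes from 3-butyn-1-ol and Cr(CO)6.
5. Order of ring formation: ring A (step 4), then both imidazole rings together (step 11); ring B is never built.

Key step: step 4

Assumption: the target is achiral, so no stereocentre has to be set; the only stereochemical element of the route is the E alkene of 3–8, which disappears on aromatisation. Ring A numbering: C1 = O-aryl, C2 = arm, C4 = OMe.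

**Route**

Step 1
Reactants: 1 3-butyn-1-ol
Product: 2 (but-3-yn-1-yloxy)triisopropylsilane
Conditions: TIPSCl, imidazole, DMF, 0 °C → rt
Reagents that add atoms: triisopropylsilyl chloride, CC(C)[Si](Cl)(C(C)C)C(C)C
Why: Standard imidazole-promoted O-silylation of a primary alcohol, giving an ether that tolerates organolithium, carbene-complex and mild acid conditions later.

Step 2
Reactants: 2 (but-3-yn-1-yloxy)triisopropylsilane
Product: 4 (E)-(4-iodobut-3-en-1-yloxy)triisopropylsilane, via alkenylzirconocene chloride 3 (not isolated)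
Conditions: Cp2Zr(H)Cl, THF, rt; then I2, THF, 0 °C
Reagents that add atoms: iodine, II
Why: Schwartz hydrozirconation adds Zr–H syn across the terminal alkyne with zirconium on the terminal carbon, and iodinolysis of the C–Zr bond with retention should give the E vinyl iodide only.

Step 3
Reactants: 4 (E)-(4-iodobut-3-en-1-yloxy)triisopropylsilane; 5 Cr(CO)6
Product: 8 pentacarbonyl[(E)-1-methoxy-5-(triisopropylsilyloxy)pent-2-en-1-ylidene]chromium, via alkenyllithium 6 (not isolated), via lithium acylchromate 7 (not isolated)
Conditions: t-BuLi (2 equiv), Et2O, −78 °C; Cr(CO)6, Et2O, −78 °C → rt; then Me3OBF4, CH2Cl2, 0 °C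
Reagents that add atoms: trimethyloxonium tetrafluoroborate, C[O+](C)C.F[B-](F)(F)F
Why: Fischer carbene synthesis, in which iodine–lithium exchange with retention of the E geometry gives an alkenyllithium that adds to a CO ligand of Cr(CO)6, and the hard Meerwein salt methylates the acylchromate on oxygen.

Step 4
Reactants: 8 pentacarbonyl[(E)-1-methoxy-5-(triisopropylsilyloxy)pent-2-en-1-ylidene]chromium; 9 trimethylsilylacetylene
Product: 11 4-methoxy-2-[2-(triisopropylsilyloxy)ethyl]-6-(trimethylsilyl)phenol, via phenol tricarbonylchromium complex 10 (not isolated)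
Conditions: HC≡CSiMe3 (2 equiv), THF (0.05 M), 50 °C, Ar; then air, Et2O, daylight, rt
Reagents that add atoms: none
Why: Thermal loss of one cis CO from 8 opens a site for the alkyne, which inserts into the Cr=C bond with its unsubstituted carbon bonding to the carbene carbon (C4–C5); a CO ligand then inserts at the silyl-bearing carbon to give a chromium-bound dienylketene (C6–C1), 6π-electrocyclisation of the ketene onto the alkenyl β-carbon closes ring A (C1–C2), and the cyclohexadienone tautomerises by loss of the C2 hydrogen to the phenol held on Cr(CO)3 (10), which air releases as 11. This is the Dötz benzannulation of an alkenyl(methoxy)carbene complex of zerovalent chromium with a terminal silylalkyne, a documented pairing in which Me3SiC≡CH stands in for acetylene, which itself tends to over-insert. Ring A is closed in the 6π-electrocyclic mode (formally a [3+2+1] assembly) and no stereocentre is created. The selectivity required is phenol formation over cyclopentannulation, furan formation and uptake of a second alkyne; chromium, the methoxy donor, an alkenyl rather than aryl carbene, THF and dilute solution all favour the six-membered ring, and the β-carbon carries the hydrogen needed for aromatisation. The sense of alkyne insertion is immaterial because C5 and C6 both end as C–H after step 5, and any isomer in which silicon has moved from C6 to the phenol oxygen is cleaved by the same acid.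

Step 5
Reactants: 11 4-methoxy-2-[2-(triisopropylsilyloxy)ethyl]-6-(trimethylsilyl)phenol
Product: 12 4-methoxy-2-[2-(triisopropylsilyloxy)ethyl]phenol
Conditions: CF3CO2H, CH2Cl2, 0 °C; aq NaHCO3
Reagents that add atoms: none
Why: Acid protodesilylation by ipso electrophilic aromatic substitution, fast at C6 because the carbon is ortho to the hydroxyl and the arenium ion is β-silicon stabilised, while the hindered primary TIPS ether should survive brief cold CF3CO2H.

Step 6
Reactants: 13 3-iodophenylacetic acid
Product: 14 2-(3-iodophenyl)ethanol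
Conditions: BH3·THF, THF, 0 °C → rt; then H2O
Reagents that add atoms: none
Why: Borane reduces a carboxylic acid chemoselectively through its acyloxyborane and leaves the aryl iodide untouched.

Step 7
Reactants: 14 2-(3-iodophenyl)ethanol
Product: 15 [2-(3-iodophenyl)ethoxy]triisopropylsilane
Conditions: TIPSCl, imidazole, DMF, rt
Reagents that add atoms: triisopropylsilyl chloride, CC(C)[Si](Cl)(C(C)C)C(C)C
Why: Routine silylation of the primary alcohol, so that only the phenol oxygen is available in the copper coupling and both arms carry the same protecting group.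

Step 8
Reactants: 12 4-methoxy-2-[2-(triisopropylsilyloxy)ethyl]phenol; 15 [2-(3-iodophenyl)ethoxy]triisopropylsilane
Product: 16 triisopropyl[2-[3-[4-methoxy-2-[2-(triisopropylsilyloxy)ethyl]phenoxy]phenyl]ethoxy]silane
Conditions: CuI (10 mol %), N,N-dimethylglycine hydrochloride (30 mol %), Cs2CO3, 1,4-dioxane, 90 °C, Ar
Reagents that add atoms: none
Why: Ligand-accelerated Ullmann diaryl ether synthesis, well suited to an electron-rich, mono-ortho-substituted phenol and an unhindered aryl iodide, with silyl ethers inert to the carbonate base in dioxane.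

Step 9
Reactants: 16 triisopropyl[2-[3-[4-methoxy-2-[2-(triisopropylsilyloxy)ethyl]phenoxy]phenyl]ethoxy]silane
Product: 17 2-[3-[2-(2-hydroxyethyl)-4-methoxyphenoxy]phenyl]ethanol
Conditions: Bu4NF, THF, 0 °C → rt; aq NH4Cl
Reagents that add atoms: none
Why: Fluoride cleaves both Si–O bonds (strong Si–F bond) and nothing else in the molecule is fluoride-sensitive.

Step 10
Reactants: 17 2-[3-[2-(2-hydroxyethyl)-4-methoxyphenoxy]phenyl]ethanol
Product: 18 2-[3-[4-methoxy-2-(2-oxoethyl)phenoxy]phenyl]acetaldehyde
Conditions: Dess–Martin periodinane, CH2Cl2, 0 °C → rt; used crude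
Reagents that add atoms: none
Why: Dess–Martin oxidation takes primary 2-arylethanols to arylacetaldehydes under near-neutral, non-aqueous conditions without over-oxidation or benzylic epimerisation issues, and the sensitive bis-aldehyde is carried on at once.

Step 11
Reactants: 18 2-[3-[4-methoxy-2-(2-oxoethyl)phenoxy]phenyl]acetaldehyde
Product: 19 lepidine C, 2-[[3-[2-(1H-imidazol-2-ylmethyl)-4-methoxyphenoxy]phenyl]methyl]-1H-imidazole
Conditions: glyoxal (40% aq), NH3 (28% aq), MeOH, 0 °C → rt
Reagents that add atoms: glyoxal, O=CC=O; ammonia, N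
Why: Twofold Debus–Radziszewski imidazole synthesis, in which each aldehyde carbon condenses with two NH3 and one glyoxal and loses three water molecules to become C2 of an N-unsubstituted imidazole, the benzylic CH2 remaining as the link.

**Compound list**

1 | 3-butyn-1-ol | C#CCCO | starting material
2 | (but-3-yn-1-yloxy)triisopropylsilane | C#CCCO[Si](C(C)C)(C(C)C)C(C)C | intermediate
3 | chlorobis(η5-cyclopentadienyl)[(E)-4-(triisopropylsilyloxy)but-1-en-1-yl]zirconium (Cp rings drawn σ-bonded) | CC(C)[Si](OCC/C=C/[Zr](Cl)(C1C=CC=C1)C1C=CC=C1)(C(C)C)C(C)C | intermediate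
4 | (E)-(4-iodobut-3-en-1-yloxy)triisopropylsilane | I/C=C/CCO[Si](C(C)C)(C(C)C)C(C)C | intermediate
5 | chromium hexacarbonyl, Cr(CO)6 | O=C=[Cr](=C=O)(=C=O)(=C=O)(=C=O)=C=O | starting material
6 | (E)-[4-(triisopropylsilyloxy)but-1-en-1-yl]lithium | [Li]/C=C/CCO[Si](C(C)C)(C(C)C)C(C)C | intermediate
7 | lithium pentacarbonyl[(E)-1-oxido-5-(triisopropylsilyloxy)pent-2-en-1-ylidene]chromate | [Li+].[O-]C(/C=C/CCO[Si](C(C)C)(C(C)C)C(C)C)=[Cr](=C=O)(=C=O)(=C=O)(=C=O)=C=O | intermediate
8 | pentacarbonyl[(E)-1-methoxy-5-(triisopropylsilyloxy)pent-2-en-1-ylidene]chromium | COC(/C=C/CCO[Si](C(C)C)(C(C)C)C(C)C)=[Cr](=C=O)(=C=O)(=C=O)(=C=O)=C=O | intermediate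
9 | trimethylsilylacetylene | C#C[Si](C)(C)C | starting material
10 | tricarbonyl[η6-4-methoxy-2-[2-(triisopropylsilyloxy)ethyl]-6-(trimethylsilyl)phenol]chromium (arene and Cr(CO)3 drawn as two components) | COc1cc(CCO[Si](C(C)C)(C(C)C)C(C)C)c(O)c([Si](C)(C)C)c1.O=C=[Cr](=C=O)=C=O | intermediate
11 | 4-methoxy-2-[2-(triisopropylsilyloxy)ethyl]-6-(trimethylsilyl)phenol | COc1cc(CCO[Si](C(C)C)(C(C)C)C(C)C)c(O)c([Si](C)(C)C)c1 | intermediate
12 | 4-methoxy-2-[2-(triisopropylsilyloxy)ethyl]phenol | COc1ccc(O)c(CCO[Si](C(C)C)(C(C)C)C(C)C)c1 | intermediate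
13 | 3-iodophenylacetic acid | OC(=O)Cc1cccc(I)c1 | starting material
14 | 2-(3-iodophenyl)ethanol | OCCc1cccc(I)c1 | intermediate
15 | [2-(3-iodophenyl)ethoxy]triisopropylsilane | CC(C)[Si](OCCc1cccc(I)c1)(C(C)C)C(C)C | intermediate
16 | triisopropyl[2-[3-[4-methoxy-2-[2-(triisopropylsilyloxy)ethyl]phenoxy]phenyl]ethoxy]silane | COc1ccc(Oc2cccc(CCO[Si](C(C)C)(C(C)C)C(C)C)c2)c(CCO[Si](C(C)C)(C(C)C)C(C)C)c1 | intermediate
17 | 2-[3-[2-(2-hydroxyethyl)-4-methoxyphenoxy]phenyl]ethanol | COc1ccc(Oc2cccc(CCO)c2)c(CCO)c1 | intermediate
18 | 2-[3-[4-methoxy-2-(2-oxoethyl)phenoxy]phenyl]acetaldehyde | COc1ccc(Oc2cccc(CC=O)c2)c(CC=O)c1 | intermediate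
19 | lepidine C | COc1ccc(Oc2cccc(Cc3ncc[nH]3)c2)c(Cc2ncc[nH]2)c1 | target

**Step count**

Total: 11 steps. Longest linear sequence: 9 steps (1 → 2 → 4 → 8 → 11 → 12 → 16 → 17 → 18 → 19; steps 1–5 and 8–11). The ring B branch (steps 6 and 7) joins at step 8.

**Steps most likely to fail**

Step 4 (benzannulation). The silyl-substituted dienylketene may be slow to cyclise and stall, a second alkyne may be taken up, cyclopentannulation may compete, or the electron-rich phenol may be oxidised during demetallation.
Fallback: keep the benzannulation but exchange the roles of the partners, so that the alkyne is an ordinary alkyl-substituted terminal alkyne and silicon sits on the carbene. The fallback sets out from alkyne 2 and Cr(CO)6 5. Commercial (E)-(2-bromovinyl)trimethylsilane (C[Si](C)(C)/C=C/Br) is exchanged with t-BuLi in Et2O at −78 °C to (E)-[2-(trimethylsilyl)ethenyl]lithium F1. This is added to Cr(CO)6 to give lithium pentacarbonyl[(E)-1-oxido-3-(trimethylsilyl)prop-2-en-1-ylidene]chromate F2, and methylation with Me3OBF4 gives pentacarbonyl[(E)-1-methoxy-3-(trimethylsilyl)prop-2-en-1-ylidene]chromium F3. Heating F3 with alkyne 2 in THF should place the alkyne substituent next to the CO-derived carbon, the usual and strongly preferred sense for terminal alkynes. The cyclohexadienone then carries H and SiMe3 on the same ring carbon and is expected to aromatise by a 1,3-shift of silicon to oxygen. This gives the tricarbonylchromium complex of the aryl silyl ether F4 and, after air, [4-methoxy-2-[2-(triisopropylsilyloxy)ethyl]phenoxy]trimethylsilane F5. If silicon stays on carbon instead, the product is 11 itself. The acid treatment of step 5 converts either to phenol 12, where the fallback rejoins the route.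

Step 11 (twofold imidazole formation). The enolisable arylacetaldehydes may undergo aldol self-condensation under ammonia, one of the two aldehydes may fail to convert, and glyoxal–ammonia self-condensation may consume reagent.
Fallback: build the imidazoles from nitriles by the Pinner/aminoacetal sequence, which also removes the sensitive bis-aldehyde of step 10. It sets out from diol 17. One-pot oxidation–amination (TEMPO cat., PhI(OAc)2, NH4OAc, MeCN/H2O) should give 2-[3-[2-(cyanomethyl)-4-methoxyphenoxy]phenyl]acetonitrile F6. HCl in MeOH at 0 °C converts it to the bis(methyl imidate) dihydrochloride F7. Aminoacetaldehyde dimethyl acetal in MeOH gives the bis[N-(2,2-dimethoxyethyl)amidine] dihydrochloride F8. Warm aqueous HCl then unmasks the aldehydes, and cyclisation and dehydration close both imidazoles. The fallback arrives at target 19.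

Step 5 (selective C–Si cleavage). The primary TIPS ether may be lost under the acid needed for protodesilylation, or C–Si cleavage may be incomplete at the short exposure that spares it.
Fallback: give up differentiating the silyl groups and rely on chemoselective phenol arylation instead. It sets out from 11. Prolonged CF3CO2H/CH2Cl2 followed by Bu4NF/THF removes all silicon to give 2-(2-hydroxyethyl)-4-methoxyphenol F9. Copper-catalysed O-arylation of F9 with the unprotected iodide 14 (CuI, picolinic acid, K3PO4, DMSO, 80 °C) should occur at the phenoxide, not at the aliphatic hydroxyls, and gives diol 17 directly. The fallback rejoins the route at 17, and steps 7–9 are not needed.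

**Further compounds**

F1 | step 4 | (E)-[2-(trimethylsilyl)ethenyl]lithium | [Li]/C=C/[Si](C)(C)C
F2 | step 4 | lithium pentacarbonyl[(E)-1-oxido-3-(trimethylsilyl)prop-2-en-1-ylidene]chromate | [Li+].[O-]C(/C=C/[Si](C)(C)C)=[Cr](=C=O)(=C=O)(=C=O)(=C=O)=C=O
F3 | step 4 | pentacarbonyl[(E)-1-methoxy-3-(trimethylsilyl)prop-2-en-1-ylidene]chromium | COC(/C=C/[Si](C)(C)C)=[Cr](=C=O)(=C=O)(=C=O)(=C=O)=C=O
F4 | step 4 | tricarbonyl[η6-[4-methoxy-2-[2-(triisopropylsilyloxy)ethyl]phenoxy]trimethylsilane]chromium (arene and Cr(CO)3 drawn as two components) | COc1ccc(O[Si](C)(C)C)c(CCO[Si](C(C)C)(C(C)C)C(C)C)c1.O=C=[Cr](=C=O)=C=O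
F5 | step 4 | [4-methoxy-2-[2-(triisopropylsilyloxy)ethyl]phenoxy]trimethylsilane | COc1ccc(O[Si](C)(C)C)c(CCO[Si](C(C)C)(C(C)C)C(C)C)c1
F6 | step 11 | 2-[3-[2-(cyanomethyl)-4-methoxyphenoxy]phenyl]acetonitrile | COc1ccc(Oc2cccc(CC#N)c2)c(CC#N)c1
F7 | step 11 | methyl 2-[3-[4-methoxy-2-(2-imino-2-methoxyethyl)phenoxy]phenyl]acetimidate dihydrochloride | COC(=N)Cc1cccc(Oc2ccc(OC)cc2CC(=N)OC)c1.Cl.Cl
F8 | step 11 | N-(2,2-dimethoxyethyl)-2-[3-[2-[2-(2,2-dimethoxyethylamino)-2-iminoethyl]-4-methoxyphenoxy]phenyl]acetamidine dihydrochloride | COC(OC)CNC(=N)Cc1cccc(Oc2ccc(OC)cc2CC(=N)NCC(OC)OC)c1.Cl.Cl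
F9 | step 5 | 2-(2-hydroxyethyl)-4-methoxyphenol | COc1ccc(O)c(CCO)c1
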